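**Retrosynthetic overview**
1. Target 24 comes from its 5,7-bis(methoxymethyl) ether 23 by one acid-catalysed acetal cleavage.
2. Ring C of 23 is made in a single operation from ring-A aryne 20 and the (S)-β-hydroxy Weinreb amide 18 (ring B plus C2–C3–C4). The alkoxide oxygen adds to C8a (O1–C8a), and the resulting C4a carbanion closes the ring on the amide carbonyl (C4–C4a).
3. Enabling feature: in ring A the two carbons shared with ring C, C4a and C8a, are adjacent, and C4a is flanked by the oxygen-bearing C5. An aryne across C4a–C8a is therefore polarized so that O1 bonds to C8a and the carbanion appears at C4a, six atoms from the C4 carbonyl (C4a–C8a–O1–C2–C3–C4).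
4. Aryne precursor 12 comes from 4-methylresorcinol by decorating the ring: two directed ortho-metalations (C6 prenyl, then C4a oxygen), bromination at C8a, and retro-Brook/triflation. Amide 18 comes from methyl 3-iodo-4-methoxybenzoate by Stille prenylation, Claisen condensation and asymmetric transfer hydrogenation, which sets C2.
5. Order of ring formation: rings A and B are bought as benzene rings; ring C is the only ring formed (step 9).

Key step: step 9

Remark: the drawn target is the (2S)-flavanone. The (S,S)-TsDPEN catalyst is assigned to the (S)-carbinol by analogy with acetophenone-type ketones; if the sense proved opposite, the (R,R)-catalyst would be used.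

**Step 1**
Reactants: 1 4-methylbenzene-1,3-diol (4-methylresorcinol)
Product: 2 2,4-bis(methoxymethoxy)-1-methylbenzene
Conditions: MOMCl (2.5 equiv), iPr2NEt, CH2Cl2, 0 → 23 °C
Reagents that add atoms: chloromethyl methyl ether COCCl
Why: Double O-alkylation of the phenols (Williamson-type etherification) installs methoxymethyl ethers that tolerate organolithiums, fluoride and KH, direct both later metalations and leave under mild acid at the end.

**Step 2**
Reactants: 2 2,4-bis(methoxymethoxy)-1-methylbenzene
Product: 4 2,4-bis(methoxymethoxy)-1-methyl-3-(3-methylbut-2-en-1-yl)benzene, via aryllithium 3 (not isolated)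
Conditions: n-BuLi, THF, 0 → 23 °C; then CuBr·SMe2 (10 mol%), prenyl bromide, −78 → 23 °C
Reagents that add atoms: 1-bromo-3-methylbut-2-ene CC(C)=CCBr
Why: Directed ortho-metalation should occur at the carbon flanked by both methoxymethoxy groups (the future C6), and copper-catalysed SN2 allylation of aryllithium 3 should give the linear prenyl arene.

**Step 3**
Reactants: 4 2,4-bis(methoxymethoxy)-1-methyl-3-(3-methylbut-2-en-1-yl)benzene
Product: 7 2,4-bis(methoxymethoxy)-5-methyl-3-(3-methylbut-2-en-1-yl)phenol, via aryllithium 5 (not isolated), via arylboronate 6 (not isolated)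
Conditions: n-BuLi, TMEDA, THF, −20 → 0 °C; B(OMe)3, −78 → 23 °C; then 30% H2O2, aq NaOH, 0 °C
Reagents that add atoms: hydrogen peroxide OO
Why: The second directed ortho-metalation can only use the one remaining hydrogen next to a methoxymethoxy group (the future C4a), and borylation followed by alkaline peroxide ipso-hydroxylation of boronate 6 turns that C–Li bond into the phenol.

**Step 4**
Reactants: 7 2,4-bis(methoxymethoxy)-5-methyl-3-(3-methylbut-2-en-1-yl)phenol
Product: 8 2-bromo-4,6-bis(methoxymethoxy)-3-methyl-5-(3-methylbut-2-en-1-yl)phenol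
Conditions: NBS (1.0 equiv), iPr2NH (10 mol%), CH2Cl2, −78 → 0 °C
Reagents that add atoms: N-bromosuccinimide O=C1CCC(=O)N1Br
Why: Amine-mediated ortho-selective electrophilic bromination of the phenol, expected to be much faster at low temperature than attack on the trisubstituted alkene, must take the single free ring position (ortho to OH, the future C8a).

**Step 5**
Reactants: 8 2-bromo-4,6-bis(methoxymethoxy)-3-methyl-5-(3-methylbut-2-en-1-yl)phenol
Product: 12 2,4-bis(methoxymethoxy)-5-methyl-3-(3-methylbut-2-en-1-yl)-6-(trimethylsilyl)phenyl trifluoromethanesulfonate, via silyl ether 9 (not isolated), via aryllithium 10 (not isolated), via lithium phenolate 11 (not isolated)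
Conditions: (Me3Si)2NH, THF, 65 °C, evaporation; n-BuLi, THF, −100 → −78 °C; Tf2O, −78 °C
Reagents that add atoms: hexamethyldisilazane C[Si](C)(C)N[Si](C)(C)C; trifluoromethanesulfonic anhydride O=S(=O)(OS(=O)(=O)C(F)(F)F)C(F)(F)F
Why: O-silylation, bromine–lithium exchange and retro-Brook (1,3 O→C) silyl migration move the trimethylsilyl group onto the carbon that carried bromine, and triflation of phenolate 11 completes the standard 2-(trimethylsilyl)aryl triflate aryne precursor.

**Step 6**
Reactants: 13 methyl 3-iodo-4-methoxybenzoate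
Product: 14 methyl 4-methoxy-3-(3-methylbut-2-en-1-yl)benzoate
Conditions: tributyl(3-methylbut-2-en-1-yl)stannane, Pd(PPh3)4 (5 mol%), DMF, 90 °C
Reagents that add atoms: tributyl(3-methylbut-2-en-1-yl)stannane CCCC[Sn](CCCC)(CCCC)CC=C(C)C
Why: Stille coupling of the aryl iodide should give the linear prenyl arene, because reductive elimination from the aryl(allyl)palladium intermediate occurs at the less substituted allyl terminus, and the ester is inert.

**Step 7**
Reactants: 14 methyl 4-methoxy-3-(3-methylbut-2-en-1-yl)benzoate; 15 N-methoxy-N-methylacetamide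
Product: 17 N-methoxy-3-[4-methoxy-3-(3-methylbut-2-en-1-yl)phenyl]-N-methyl-3-oxopropanamide, via lithium enolate 16 (not isolated)
Conditions: LiN(iPr)2 (2.2 equiv), 15 (2.2 equiv), THF, −78 °C; then 14, −78 → −40 °C; 1 M HCl
Reagents that add atoms: none
Why: Crossed Claisen condensation of the amide enolate 16 and the non-enolizable benzoate is driven by deprotonation of the β-keto amide by the second equivalent of enolate.

**Step 8**
Reactants: 17 N-methoxy-3-[4-methoxy-3-(3-methylbut-2-en-1-yl)phenyl]-N-methyl-3-oxopropanamide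
Product: 18 (3S)-3-hydroxy-N-methoxy-3-[4-methoxy-3-(3-methylbut-2-en-1-yl)phenyl]-N-methylpropanamide
Conditions: RuCl[(S,S)-TsDPEN](p-cymene) (1 mol%), HCO2H/Et3N (5:2), DMF, 30 °C
Reagents that add atoms: none
Why: Noyori asymmetric transfer hydrogenation of the aryl ketone sets the future C2, the (S,S)-ligand being expected to give the (S)-carbinol by the CH/π model for aryl ketones, while the alkene and the N–O bond are not reduced.

**Step 9**
Reactants: 18 (3S)-3-hydroxy-N-methoxy-3-[4-methoxy-3-(3-methylbut-2-en-1-yl)phenyl]-N-methylpropanamide; 12 2,4-bis(methoxymethoxy)-5-methyl-3-(3-methylbut-2-en-1-yl)-6-(trimethylsilyl)phenyl trifluoromethanesulfonate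
Product: 23 (2S)-5,7-bis(methoxymethoxy)-2-[4-methoxy-3-(3-methylbut-2-en-1-yl)phenyl]-8-methyl-6-(3-methylbut-2-en-1-yl)-2,3-dihydro-4H-chromen-4-one, via potassium alkoxide 19 (not isolated), via aryne 20 (not isolated), via aryl anion 21 (not isolated), via hemiaminal alkoxide 22 (not isolated)
Conditions: KH (1.05 equiv), 18-crown-6, THF, 0 °C; then 12 (1.3 equiv), KF (3 equiv), 0 → 23 °C; AcOH, −20 °C, then H2O
Reagents that add atoms: none
Why: Proposed new method: potassium alkoxide 19 adds through oxygen to C8a of aryne 20 (released from 12 by fluoride), the C4a aryl anion 21 attacks the Weinreb amide carbonyl six atoms away, and hemiaminal alkoxide 22 persists until the acetic acid quench releases ketone 23; the closest known reaction type is the fluoride-triggered aryne annulation of salicylate esters to xanthones (phenoxide addition, then acyl capture of the aryl anion), extended here from a phenoxide to an aliphatic benzylic alkoxide and from an ester to a Weinreb amide, and supported by the known O-arylation of aliphatic alcohols by arynes and by Parham cyclizations of aryllithiums onto such amides. Ring C closes by a 6-exo-trig acyl addition that forms the C4–C4a bond, directly after the intermolecular O1–C8a bond. No stereocenter is created: C2 comes from 18 with its C–O bond untouched, and the C4 hemiaminal center of 22 is destroyed on work-up. The step needs O-attack at C8a rather than C4a, which the C5 methoxymethoxy group next to C4a should secure by polarizing the aryne (3-alkoxyaryne rule: nucleophile at the distal carbon, carbanion next to oxygen) against the weak opposite bias of the C8 methyl group. It also needs acyl capture to outrun protonation of 21, which KH (no conjugate acid), THF and the 1,6-placement of the amide favour, and it needs C2 to survive base, which should hold because no enolizable ketone and no expelled alkoxide exist until the quench.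

**Step 10**
Reactants: 23 (2S)-5,7-bis(methoxymethoxy)-2-[4-methoxy-3-(3-methylbut-2-en-1-yl)phenyl]-8-methyl-6-(3-methylbut-2-en-1-yl)-2,3-dihydro-4H-chromen-4-one
Product: 24 (2S)-5,7-dihydroxy-2-[4-methoxy-3-(3-methylbut-2-en-1-yl)phenyl]-8-methyl-6-(3-methylbut-2-en-1-yl)-2,3-dihydro-4H-chromen-4-one
Conditions: HCl (1.25 M in MeOH), THF, 0 → 23 °C
Reagents that add atoms: none
Why: Acid-catalysed acetal exchange with methanol should remove both methoxymethyl groups (the chelated 5-O ether first), dilute acid and low temperature being chosen so that the freed hydroxyls do not add to the C6 prenyl group and the aryl methyl ether and C2 stay untouched.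

**Compound list**
1 | 4-methylbenzene-1,3-diol (4-methylresorcinol) | Cc1ccc(O)cc1O | starting material
2 | 2,4-bis(methoxymethoxy)-1-methylbenzene | Cc1ccc(OCOC)cc1OCOC | intermediate
3 | [2,6-bis(methoxymethoxy)-3-methylphenyl]lithium | Cc1ccc(OCOC)c([Li])c1OCOC | intermediate
4 | 2,4-bis(methoxymethoxy)-1-methyl-3-(3-methylbut-2-en-1-yl)benzene | Cc1ccc(OCOC)c(CC=C(C)C)c1OCOC | intermediate
5 | [2,4-bis(methoxymethoxy)-5-methyl-3-(3-methylbut-2-en-1-yl)phenyl]lithium | Cc1cc([Li])c(OCOC)c(CC=C(C)C)c1OCOC | intermediate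
6 | dimethyl [2,4-bis(methoxymethoxy)-5-methyl-3-(3-methylbut-2-en-1-yl)phenyl]boronate | Cc1cc(B(OC)OC)c(OCOC)c(CC=C(C)C)c1OCOC | intermediate
7 | 2,4-bis(methoxymethoxy)-5-methyl-3-(3-methylbut-2-en-1-yl)phenol | Cc1cc(O)c(OCOC)c(CC=C(C)C)c1OCOC | intermediate
8 | 2-bromo-4,6-bis(methoxymethoxy)-3-methyl-5-(3-methylbut-2-en-1-yl)phenol | Cc1c(Br)c(O)c(OCOC)c(CC=C(C)C)c1OCOC | intermediate
9 | [2-bromo-4,6-bis(methoxymethoxy)-3-methyl-5-(3-methylbut-2-en-1-yl)phenoxy](trimethyl)silane | Cc1c(Br)c(O[Si](C)(C)C)c(OCOC)c(CC=C(C)C)c1OCOC | intermediate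
10 | {3,5-bis(methoxymethoxy)-6-methyl-4-(3-methylbut-2-en-1-yl)-2-[(trimethylsilyl)oxy]phenyl}lithium | Cc1c([Li])c(O[Si](C)(C)C)c(OCOC)c(CC=C(C)C)c1OCOC | intermediate
11 | lithium 2,4-bis(methoxymethoxy)-5-methyl-3-(3-methylbut-2-en-1-yl)-6-(trimethylsilyl)phenolate | Cc1c([Si](C)(C)C)c([O-])c(OCOC)c(CC=C(C)C)c1OCOC.[Li+] | intermediate
12 | 2,4-bis(methoxymethoxy)-5-methyl-3-(3-methylbut-2-en-1-yl)-6-(trimethylsilyl)phenyl trifluoromethanesulfonate | Cc1c([Si](C)(C)C)c(OS(=O)(=O)C(F)(F)F)c(OCOC)c(CC=C(C)C)c1OCOC | intermediate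
13 | methyl 3-iodo-4-methoxybenzoate | COC(=O)c1ccc(OC)c(I)c1 | starting material
14 | methyl 4-methoxy-3-(3-methylbut-2-en-1-yl)benzoate | COC(=O)c1ccc(OC)c(CC=C(C)C)c1 | intermediate
15 | N-methoxy-N-methylacetamide | CC(=O)N(C)OC | starting material
16 | lithium 1-[methoxy(methyl)amino]ethen-1-olate (lithium enolate of 15) | C=C([O-])N(C)OC.[Li+] | intermediate
17 | N-methoxy-3-[4-methoxy-3-(3-methylbut-2-en-1-yl)phenyl]-N-methyl-3-oxopropanamide | CON(C)C(=O)CC(=O)c1ccc(OC)c(CC=C(C)C)c1 | intermediate
18 | (3S)-3-hydroxy-N-methoxy-3-[4-methoxy-3-(3-methylbut-2-en-1-yl)phenyl]-N-methylpropanamide | COc1ccc([C@@H](O)CC(=O)N(C)OC)cc1CC=C(C)C | intermediate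
19 | potassium (1S)-3-[methoxy(methyl)amino]-1-[4-methoxy-3-(3-methylbut-2-en-1-yl)phenyl]-3-oxopropan-1-olate | COc1ccc([C@@H]([O-])CC(=O)N(C)OC)cc1CC=C(C)C.[K+] | intermediate
20 | 1,2-didehydro-3,5-bis(methoxymethoxy)-6-methyl-4-(3-methylbut-2-en-1-yl)benzene (ring-A aryne, triple bond C4a–C8a) | CC1=C(OCOC)C(CC=C(C)C)=C(OCOC)C#C1 | intermediate
21 | potassium 2-{(1S)-3-[methoxy(methyl)amino]-1-[4-methoxy-3-(3-methylbut-2-en-1-yl)phenyl]-3-oxopropoxy}-4,6-bis(methoxymethoxy)-3-methyl-5-(3-methylbut-2-en-1-yl)benzen-1-ide | COc1ccc([C@@H](Oc2[c-]c(OCOC)c(CC=C(C)C)c(OCOC)c2C)CC(=O)N(C)OC)cc1CC=C(C)C.[K+] | intermediate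
22 | potassium (2S)-4-[methoxy(methyl)amino]-5,7-bis(methoxymethoxy)-2-[4-methoxy-3-(3-methylbut-2-en-1-yl)phenyl]-8-methyl-6-(3-methylbut-2-en-1-yl)-3,4-dihydro-2H-chromen-4-olate (both C4 epimers) | COc1ccc([C@@H]2CC([O-])(N(C)OC)c3c(OCOC)c(CC=C(C)C)c(OCOC)c(C)c3O2)cc1CC=C(C)C.[K+] | intermediate
23 | (2S)-5,7-bis(methoxymethoxy)-2-[4-methoxy-3-(3-methylbut-2-en-1-yl)phenyl]-8-methyl-6-(3-methylbut-2-en-1-yl)-2,3-dihydro-4H-chromen-4-one | COc1ccc([C@@H]2CC(=O)c3c(OCOC)c(CC=C(C)C)c(OCOC)c(C)c3O2)cc1CC=C(C)C | intermediate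
24 | (2S)-5,7-dihydroxy-2-[4-methoxy-3-(3-methylbut-2-en-1-yl)phenyl]-8-methyl-6-(3-methylbut-2-en-1-yl)-2,3-dihydro-4H-chromen-4-one | COc1ccc([C@@H]2CC(=O)c3c(O)c(CC=C(C)C)c(O)c(C)c3O2)cc1CC=C(C)C | target

**Step count and risks**
Total steps: 10. Longest linear sequence: 7 (steps 1–5, 9, 10); the ring-B branch (steps 6–8) joins at step 9.

Steps most likely to fail:

Step 9 (proposed annulation). The C4a carbanion may be protonated (by trace water, the C3 or C2 hydrogens or the crown ether) before it reaches the amide, so that only O-arylation occurs. The alkoxide may also attack the triflate sulfur instead of triggering the aryne, and slow acyl capture would open the way to β-elimination of the aryloxide. The fallback is stepwise and uses known reaction types; it sets out from 18 and 12. Plain aryne O–H insertion of the neutral alcohol (KF, 18-crown-6, THF, 60 °C, no KH) should give the aryl ether (3S)-3-[3,5-bis(methoxymethoxy)-2-methyl-4-(3-methylbut-2-en-1-yl)phenoxy]-N-methoxy-3-[4-methoxy-3-(3-methylbut-2-en-1-yl)phenyl]-N-methylpropanamide F1, with the same regiochemistry and C2 untouched. Its only ring-A hydrogen, at the C4a position between two oxygens, is then brominated (NBS, CH2Cl2, −78 °C) to (3S)-3-[2-bromo-3,5-bis(methoxymethoxy)-6-methyl-4-(3-methylbut-2-en-1-yl)phenoxy]-N-methoxy-3-[4-methoxy-3-(3-methylbut-2-en-1-yl)phenyl]-N-methylpropanamide F2. Parham cyclization (n-BuLi, THF, −100 °C, AcOH quench) closes the same C4–C4a bond and comes back to the route at 23.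

Step 4 (bromination). Electrophilic bromine may attack the trisubstituted prenyl double bond, with capture of the bromonium ion by a neighbouring acetal oxygen, or the very electron-rich phenol may be oxidized to a quinone. The fallback replaces electrophilic halogenation by directed metalation and sets out from 7. O-carbamoylation with isopropyl isocyanate (Et3N, CH2Cl2) gives 2,4-bis(methoxymethoxy)-5-methyl-3-(3-methylbut-2-en-1-yl)phenyl propan-2-ylcarbamate F3. In situ N-silylation (TMSOTf, TMEDA), carbamate-directed ortho-lithiation of the only ring hydrogen (n-BuLi, TMEDA, Et2O, −78 °C) and TMSCl give 2,4-bis(methoxymethoxy)-5-methyl-3-(3-methylbut-2-en-1-yl)-6-(trimethylsilyl)phenyl propan-2-ylcarbamate F4. One-pot carbamate cleavage (DBU, Et2NH, MeCN, 40 °C) and triflation (PhNTf2) come back to the route at 12, so step 5 is bypassed as well.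

Step 7 (Claisen condensation). The thermally labile enolate 16 may fragment (loss of formaldehyde) faster than it is acylated by the electron-rich, weakly electrophilic benzoate, and proton exchange may stall the condensation. The fallback builds the β-keto amide by acylketene chemistry and sets out from 14. Saponification (LiOH, THF/H2O) gives 4-methoxy-3-(3-methylbut-2-en-1-yl)benzoic acid F5. Condensation with Meldrum's acid (DCC, DMAP, CH2Cl2) gives 5-{hydroxy[4-methoxy-3-(3-methylbut-2-en-1-yl)phenyl]methylidene}-2,2-dimethyl-1,3-dioxane-4,6-dione F6. Heating F6 with N,O-dimethylhydroxylamine (toluene, 80 °C) should give the β-keto amide with loss of acetone and carbon dioxide, coming back to the route at 17.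

Further compounds
F1 | step 9 | (3S)-3-[3,5-bis(methoxymethoxy)-2-methyl-4-(3-methylbut-2-en-1-yl)phenoxy]-N-methoxy-3-[4-methoxy-3-(3-methylbut-2-en-1-yl)phenyl]-N-methylpropanamide | COc1ccc([C@@H](Oc2cc(OCOC)c(CC=C(C)C)c(OCOC)c2C)CC(=O)N(C)OC)cc1CC=C(C)C
F2 | step 9 | (3S)-3-[2-bromo-3,5-bis(methoxymethoxy)-6-methyl-4-(3-methylbut-2-en-1-yl)phenoxy]-N-methoxy-3-[4-methoxy-3-(3-methylbut-2-en-1-yl)phenyl]-N-methylpropanamide | COc1ccc([C@@H](Oc2c(Br)c(OCOC)c(CC=C(C)C)c(OCOC)c2C)CC(=O)N(C)OC)cc1CC=C(C)C
F3 | step 4 | 2,4-bis(methoxymethoxy)-5-methyl-3-(3-methylbut-2-en-1-yl)phenyl propan-2-ylcarbamate | Cc1cc(OC(=O)NC(C)C)c(OCOC)c(CC=C(C)C)c1OCOC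
F4 | step 4 | 2,4-bis(methoxymethoxy)-5-methyl-3-(3-methylbut-2-en-1-yl)-6-(trimethylsilyl)phenyl propan-2-ylcarbamate | Cc1c([Si](C)(C)C)c(OC(=O)NC(C)C)c(OCOC)c(CC=C(C)C)c1OCOC
F5 | step 7 | 4-methoxy-3-(3-methylbut-2-en-1-yl)benzoic acid | OC(=O)c1ccc(OC)c(CC=C(C)C)c1
F6 | step 7 | 5-{hydroxy[4-methoxy-3-(3-methylbut-2-en-1-yl)phenyl]methylidene}-2,2-dimethyl-1,3-dioxane-4,6-dione | CC1(C)OC(=O)C(=C(O)c2ccc(OC)c(CC=C(C)C)c2)C(=O)O1
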